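Percent of the starting material charged is the unit of every reading here, and that unit hides the concentration of the flask, a setting in which dawn differs from the east run.

| setting | east | dawn | dusk | summer |
|---|---|---|---|---|
| starting material | 0.75 M | 0.50 M | 0.50 M | 0.50 M |
| reagent | 1.2 equiv | 1.20 equiv | 1.20 equiv | 1.20 equiv |
| free catalyst | 0.066 mol% | 0.066 mol% | 0.066 mol% | 0.066 mol% |
| temperature | 30 °C | 30 °C |  | 0 °C |
| remark | run made earlier |  | at 0 °C until 20 h, from then on at 30 °C |  |
| time |  | 25 h | 25 h | 25 h |

east run (percent of the starting material charged)

| time / h | target / % | starting material / % |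
|---|---|---|
| 1.50 | 2.1 | 90.1 |
| 3.00 | 2.7 | 88.1 |
| 5.00 | 5.8 | 86.2 |
| 6.00 | 6.8 | 84.8 |
| 8.00 | 8.9 | 83.2 |

(readings scatter by 0.5 percentage points)

- the earlier runs do not show what temperature does; that part of a forecast is a guess
- no earlier run changes the charge of free catalyst; that part of a forecast is a guess

1. the best flask by amount of target, in percent of the starting material charged; "all alike" if 1.5 percentage points covers them all (dawn / dusk / summer / all alike)
2. amount of target at the end, in percent of the starting material charged, dawn
3. amount of target at the end, in percent of the starting material charged, dusk
4. amount of target at the end, in percent of the starting material charged, summer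

In the east run, starting material and target together fall short of the charge by 7.80% at the first reading and by 7.90% at the last, so a share of the charge sits unread, and it does not grow. Target still climbs, to 8.9% at 8.00 h. That gives the pace, the share of the charge turned into target per hour, 0.0111 h⁻¹.

But no earlier run varies a concentration, so how the pace moves is a choice. The choice here is one step that takes starting material, reagent and free catalyst once each. With equivalents and mol% held, each of these scales with c(starting material), so the rate in M per hour goes with the cube and the pace with the square. Dawn's pace at the outset is then 0.00494 h⁻¹, about half of the east run's. As the flask runs, this pace falls with the share of starting material left and with the share of reagent left, reagent being charged at 1.20 equiv, and integrating that gives 11.1% at 25 h. The hours at 0 °C remain a guess, and this reckoning puts no number on them.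

The forecast names dawn as best, with 23% (15% to 30%) for dawn, 7% (4% to 11%) for dusk and 2.5% (0.8% to 7%) for summer. Its ground is a rise that “looks near zero-order in substrate with the catalyst saturated”, so its dawn stands higher than the reckoning above.

The flasks come out all alike: dawn 12.3%, dusk 11.8%, summer 11.6%, a spread smaller than 1.5 percentage points.

    starting material + free catalyst ⇌ free catalyst + open intermediate (K = 0.167, k = 1380 M⁻¹ h⁻¹, Ea = 48.0 kJ mol⁻¹, ΔH = −14.0 kJ mol⁻¹)
    free catalyst + open intermediate ⇌ catalyst intermediate (K = 3.23 M⁻¹, k = 249 M⁻¹ h⁻¹, Ea = 63.0 kJ mol⁻¹, ΔH = −56.0 kJ mol⁻¹)
    reagent + catalyst intermediate → free catalyst + target (k = 123 M⁻¹ h⁻¹, Ea = 55.0 kJ mol⁻¹)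
    reagent → decomposition product (k = 2.76 × 10⁻⁵ h⁻¹, Ea = 116 kJ mol⁻¹)
    (constants at 0 °C)

A neighbouring flask is dawn with 0.26 mol% of free catalyst. Its pace, taken in proportion to the loading, is 0.0195 h⁻¹, and the same integration gives 33.7% at 25 h. That flask gives 36.5%, with free catalyst, the resting state, at 99.3% of the catalyst charged and 58.2% of the starting material still there.

The earlier runs and the new flask are simulated for substances that don't exist; the scatter is artificial.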